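## Structural features

Ustusoic acid B is a drimane: a trans-fused decalin in which ring A (C1–C5, C10) carries only the C4 gem-dimethyl group and ring B (C5–C10) carries every functional group. Ring B holds the axial 6β-ester of (2E,4E,6E)-octa-2,4,6-trienoic acid, a C7=C8 double bond whose C8 bears the aldehyde C12, a fully substituted C9 with an α-hydroxyl and the β-carboxyl C11, and the quaternary C10 with its β-methyl group. The four stereocentres C6, C5, C10 and C9 are contiguous (5S,6R,9S,10S, that is 5α-H, 6β-O, 9α-OH, 10β-CH3), and C9 and C10 are neighbouring fully substituted carbons. The fragile groups are the trienoate (oxidants, nucleophiles, hydrogenation), the enal with its γ-acyloxy group at C6 (base), and the tertiary α-hydroxy acid beside the aldehyde, which can close to a five-membered lactol and which lactonises whenever C12 passes through the alcohol level. The real difficulty is C9: its carbon substituent sits on the β-face, syn to the C10 methyl group, so C11 cannot be added to a C9 ketone, which nucleophiles attack from the α-face. A second difficulty is the 6β-oxygen, syn-axial to the C10 and 4β methyl groups: easy to create by α-face hydride delivery, hard to acylate. The key step exploits the fact that ring B is oxygenated para (C6 and C9) and carries one-carbon substituents on C8 and C10, the pattern of 2,6-dimethyl-1,4-benzoquinone, while the C1–C10 and C4–C5 bonds of ring A with the gem-dimethyl terminus map onto a 2-silyloxydiene derived from mesityl oxide.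

## Logic of the disconnections

24 ⇒ 23. No skeletal bond is cut; the C11 carboxyl is carried as a tert-butyl ester. A free acid beside the C12 aldehyde cannot be present while O6 is acylated, and the tert-butyl group leaves by acid alone, without base, nucleophile or metal. The demand is that 23 tolerates brief strong acid, which it should, because cations at C6 and C9 would be destabilised by the neighbouring carbonyl groups.

23 ⇒ 18 + 21. The O6–acyl bond is cut. The trienoate is incompatible with every oxidation used on ring B, so it is attached after all of them. This removes eight carbons and three alkenes. The forward step must acylate an axial, doubly shielded secondary alcohol next to an enal without deconjugating the activated acid.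

21 ⇒ 19. The C2′=C3′ bond of the side chain is cut, a two-carbon extension of a commercial dienal. The forward step must give the 2E alkene, which a condensation–decarboxylation does.

18 ⇒ 17 ⇒ 16. The O6–Si bond (protecting group) and the C12–O bonds are traced back to a silyl ether and a methyl group. C12 is a methyl because it is one of the two equivalent methyls of 4. On the fully substituted alkene carbon C8 the only allylic hydrogens are those of C12, so the site of oxidation is fixed by the structure. The forward step must reach the aldehyde without leaving an alcohol that could lactonise onto C11, hence the hindered ester in 16.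

16 ⇒ 15 ⇒ 13. The ester and the oxidation level of C11 are traced back to a primary alcohol. The tertiary C9 hydroxyl needs no protection. The demand is oxidation of a neopentyl primary alcohol without cleavage of the 9,11-glycol.

13 ⇒ 12. The C9–O and C11–O bonds are cut. This is the answer to the C9 problem: carbon is put on first as an sp2 methylene and oxygen is then delivered to the open α-face, the reverse of adding carbon to a ketone. One stereocentre and two oxygens disappear. The forward step needs α-face selectivity (from the C10 methyl group) and preference for the exocyclic alkene over C7=C8.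

12 ⇒ 11. The C9=C11 bond is cut, leaving a C9 ketone. The forward olefination must succeed on a ketone flanked by the quaternary C10 and the substituted C8; the absence of α-hydrogens makes a basic ylide acceptable.

11 ⇒ 10 ⇒ 9 ⇒ 8. Unsaturation and oxygen are put back at C2. The C2 oxygen is the price of the activating group on the diene and is removed as enol ether → enol triflate → alkene → alkane. The demand is hydrogenation of C2=C3 beside C7=C8, which is why it is done while C7=C8 is a hindered trisubstituted enone and before the exocyclic alkene exists.

8 ⇒ 7 ⇒ 6. The O6–Si bond and the C6–H bond are cut, leaving the ene-dione. Reduction differentiates the two carbonyls: the less shielded C6 is reduced, C9 is kept for C11. The forward step must be regioselective, 1,2-selective and deliver hydride from the α-face.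

6 ⇒ 5. Only the configuration at C5 changes. The trans fusion is traced to the cis fusion that a cycloaddition must give. The forward step relies on enolisation of the C6 ketone and a preference for 5α-H.

5 ⇒ 3 + 4. The C1–C10 and C4–C5 bonds are cut, opening ring A. A bicyclic compound with two stereocentres becomes two achiral pieces, one commercial. The forward step must bond the CH2 terminus of 3 to the methyl-bearing carbon of 4 and choose one face. There is no site problem, because the two double bonds of 4 are related by a twofold axis. A quinone already oxidised at C12 would save a late step but would make the two double bonds different, so the symmetric 4 is kept. The bulky silyl group of 3 is kept as well: it protects the dienol ether against the acidic catalyst and is later exchanged directly for triflate.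

3 ⇒ 1. The O–Si bond is cut. The forward step needs kinetic deprotonation at the α′-methyl group.

## Other disconnections considered

Alternative 1: The cut is C5–C6 and C9–C10. Ring B would be assembled from 3-hydroxy-4-methyl-2-pyrone A1 (C6 to C9 with C11 and C12) and 2,4,4-trimethylcyclohex-2-enone A2 (ring A with a C1 ketone).
- Forward step: a bifunctional cinchona catalyst deprotonates A1, its C6 adds to the β-carbon of A2 (future C5), and the enolate closes onto the hydroxyl-bearing carbon of the pyrone (future C9) to give the bridged lactone A3.
- In favour: one step installs O6, the 9α-hydroxyl and C11 at the carboxyl level, and the bridge forces O6 and C11 onto the same face. On C9 and C11 this is better than the chosen plan, which spends steps 9 to 11 there.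
- Against: A2 is a trisubstituted enone with a neopentyl β-carbon and an α-methyl group, a poor acceptor for a weak nucleophile. The closing bond joins two fully substituted carbons. A3 is necessarily cis-fused (5β-H) and, unlike 5, has no C6 ketone through which C5 could epimerise, so lactone opening, oxidation, epimerisation and re-reduction would be needed. The C1 ketone beside C10 must also be removed.
- Comparison: equal to the chosen plan in leaving C12 as a methyl group and one superfluous ring-A oxygen; better at C9; worse at C5 and in the reactivity it demands of its key step. Its total length is not expected to be shorter once C5 and C1 are corrected.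

Alternative 2: The cut is C6–O and C9–O.
- Forward step: the ring-B diene ester A4 takes up singlet oxygen across C6 and C9 on the α-face, opposite the C10 methyl group, to give the endoperoxide A5. An amine base then removes H6, the only hydrogen on a peroxide-bearing carbon, and gives the 9α-hydroxy enone A6.
- In favour: both ring-B oxygens and the C9 stereocentre come from one operation, the direction of the fragmentation is unambiguous, and C11 is already an ester. From the 7-en-6-one stage on this is shorter and mechanistically cleaner than steps 9 to 12 of the chosen plan, so here it is the better route.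
- Against: it presupposes A4, a trans-drimane with C5 and C10 already set in one enantiomeric series, so the skeleton and the absolute configuration are displaced rather than solved. A diene conjugated to an ester is a slow partner for singlet oxygen and offers allylic hydrogens for a competing ene reaction. A methyl ester on a tertiary centre would be hard to remove at the end beside the trienoate, so another ester would be needed.
- Comparison: equal on the remaining tasks (α-face reduction of C6, oxidation of C12, acylation). The chosen plan is stronger in building skeleton and configuration from achiral commercial materials in one catalytic step.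

Alternative 3: The cut is C5–C10 and C8–C9; both rings come from the acyclic triene A7.
- Forward step: the oxazaborolidinium-activated enoate (C9=C10) is attacked by the tethered silyloxydiene (C5=C6–C7=C8) to give the trans-fused A8.
- In favour: the trans fusion is set directly, so no epimerisation is needed. Ring A carries no superfluous oxygen, which saves the three deoxygenation steps. C11 arrives as an ester and C6 as an enol ether ready for dehydrogenation to the 7-en-6-one. On these three points it is better than the chosen plan.
- Against: the dienophile is a β,β-disubstituted enoate, far weaker than a quinone, and the C5–C10 bond must join a neopentyl diene terminus to a carbon that becomes quaternary. A7 needs its own multistep, geometry-defined synthesis. Two of the four stereocentres that the step sets (C8 and C9) are later erased or remade.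
- Comparison: the same family of catalysis as the chosen plan; fewer steps after the key step but more before it; equal on C12 and on the late C6 and C9 chemistry.

Key step: step 2

Assumption: the (R)-configured oxazaborolidinium salt is taken to expose the quinone face that leads to the 10S adduct 5, as the usual C–H···O binding model predicts; if the sense proves opposite, its (S)-enantiomer is used and nothing else changes.

Remark: drimane numbering is used throughout; C11 is the carbon on C9, C12 the carbon on C8, and every compound from 5 onward has the 10β-methyl group.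

## Route

Step 1
Reactants: 1 mesityl oxide (4-methylpent-3-en-2-one)
Product: 3 4-methyl-2-(triisopropylsilyloxy)penta-1,3-diene, via lithium 4-methylpenta-1,3-dien-2-olate 2 (not isolated)
Conditions: LiN(iPr)2, THF, −78 °C; then iPr3SiOTf, −78 → 0 °C
Reagents that add atoms: triisopropylsilyl trifluoromethanesulfonate, CC(C)[Si](OS(=O)(=O)C(F)(F)F)(C(C)C)C(C)C
Why: LiN(iPr)2 removes a proton from the α′-methyl group under kinetic control, and the hard silyl triflate traps the cross-conjugated lithium dienolate on oxygen; this is ordinary silyl enol ether formation and creates no stereocentre.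

Step 2
Reactants: 3 4-methyl-2-(triisopropylsilyloxy)penta-1,3-diene; 4 2,6-dimethyl-1,4-benzoquinone
Product: 5 2-(triisopropylsilyloxy)-11-nor-5β-drima-2,7-diene-6,9-dione (cis-fused adduct; 10β-methyl)
Conditions: 3 (1.5 equiv), (R)-1-(2-methylphenyl)-3,3-diphenyltetrahydro-1H,3H-pyrrolo[1,2-c][1,3,2]oxazaborole·HNTf2 (20 mol %), CH2Cl2, −78 → −40 °C; Et3N quench
Reagents that add atoms: none
Why: The protonated oxazaborolidine binds the C6 carbonyl oxygen of 4, the more basic and the only unhindered one, flanked by two vinylic C–H bonds, and this places the largest LUMO coefficient on the methyl-bearing β-carbon (future C10). The diene reacts through its s-cis form, its most nucleophilic terminus (the CH2 of the silyl enol ether) bonding to C10 and the CMe2 terminus to C5 in a concerted but asynchronous endo [4+2] cycloaddition; the closest known reaction type is the enantioselective Diels–Alder reaction of quinones with 2-silyloxy-1,3-dienes under chiral oxazaborolidinium catalysis. Ring A is closed in this single intermolecular cycloaddition, both of its new bonds (C1–C10 and C4–C5) being formed suprafacially on each partner. C10 is set by the catalyst, whose aryl group covers one face of the bound quinone double bond, and C5 follows from C10 because the addition is suprafacial, so that H5 and the C10 methyl group end up cis. The step needs regioselectivity and enantiofacial selectivity but no site selectivity: the first comes from carbonyl-selective coordination together with the polarised diene (which also avoids a vicinal quaternary pair), the second from the catalyst, and the third is not required because the two double bonds of 4 are related by a twofold axis. The 2-silyloxy group destabilises the s-trans conformer and so offsets the s-cis penalty of the Z-methyl group, and the quaternary C10 prevents aromatisation of the adduct.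

Step 3
Reactants: 5 2-(triisopropylsilyloxy)-11-nor-5β-drima-2,7-diene-6,9-dione
Product: 6 2-(triisopropylsilyloxy)-11-nor-5α-drima-2,7-diene-6,9-dione (trans-fused)
Conditions: DBU (0.3 equiv), toluene, 23 °C, argon
Reagents that add atoms: none
Why: C5–H is the only enolisable hydrogen of the ene-dione, so the amidine base epimerises C5 alone through the C6 dienolate while the quaternary C10 cannot change; the 5α-H trans fusion is expected to be the thermodynamic product, as in 6-oxodrimanes, which puts C5 under thermodynamic control relative to C10. The silyl enol ether is inert to DBU.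

Step 4
Reactants: 6 2-(triisopropylsilyloxy)-11-nor-5α-drima-2,7-diene-6,9-dione
Product: 7 6β-hydroxy-2-(triisopropylsilyloxy)-11-nor-5α-drima-2,7-dien-9-one
Conditions: NaBH4, CeCl3·7H2O, MeOH–CH2Cl2, −78 °C
Reagents that add atoms: none
Why: Luche reduction adds hydride 1,2 to the C6 carbonyl, which is less shielded than C9 (flanked by the quaternary C10 and the methyl-bearing C8), and only from the α-face because the β-face is closed by the syn-axial C10 and 4β methyl groups; C6 is thus set as the axial 6β-alcohol under substrate control. Once C6 is sp3, C5 can no longer epimerise.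

Step 5
Reactants: 7 6β-hydroxy-2-(triisopropylsilyloxy)-11-nor-5α-drima-2,7-dien-9-one
Product: 8 6β-(tert-butyldimethylsilyloxy)-2-(triisopropylsilyloxy)-11-nor-5α-drima-2,7-dien-9-one
Conditions: tBuMe2SiOTf, 2,6-lutidine, CH2Cl2, −78 → 0 °C
Reagents that add atoms: tert-butyldimethylsilyl trifluoromethanesulfonate, CC(C)(C)[Si](C)(C)OS(=O)(=O)C(F)(F)F
Why: A silyl triflate with a hindered pyridine base silylates even this axial, doubly flanked alcohol (standard silyl ether formation); the ether shields O6 from the base of step 9 and the oxidants of steps 10, 11 and 13 and withdraws electron density from C7=C8.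

Step 6
Reactants: 8 6β-(tert-butyldimethylsilyloxy)-2-(triisopropylsilyloxy)-11-nor-5α-drima-2,7-dien-9-one
Product: 9 6β-(tert-butyldimethylsilyloxy)-9-oxo-11-nor-5α-drima-2,7-dien-2-yl trifluoromethanesulfonate
Conditions: CsF, PhNTf2, DME, 23 °C
Reagents that add atoms: N-phenylbis(trifluoromethanesulfonimide), O=S(=O)(N(c1ccccc1)S(=O)(=O)C(F)(F)F)C(F)(F)F
Why: Fluoride cleaves the O–Si bond of the silyl enol ether (the alkyl silyl ether reacts far more slowly under anhydrous conditions) and the cesium enolate is trapped on oxygen by PhNTf2, a known one-flask exchange of a triisopropylsilyl enol ether for an enol triflate that keeps the C2=C3 position.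

Step 7
Reactants: 9 6β-(tert-butyldimethylsilyloxy)-9-oxo-11-nor-5α-drima-2,7-dien-2-yl trifluoromethanesulfonate
Product: 10 6β-(tert-butyldimethylsilyloxy)-11-nor-5α-drima-2,7-dien-9-one
Conditions: Pd(OAc)2 (5 mol %), PPh3 (10 mol %), HCO2H, nBu3N, DMF, 60 °C
Reagents that add atoms: none
Why: Oxidative addition of the enol triflate to zerovalent palladium (formed in the flask from Pd(OAc)2 and PPh3), exchange of triflate for formate, loss of CO2 and reductive elimination replace C–OTf by C–H (palladium-catalysed formate reduction of enol triflates); the hindered enone is not reduced by the palladium hydride under these conditions.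

Step 8
Reactants: 10 6β-(tert-butyldimethylsilyloxy)-11-nor-5α-drima-2,7-dien-9-one
Product: 11 6β-(tert-butyldimethylsilyloxy)-11-nor-5α-drim-7-en-9-one
Conditions: H2 (1 atm), RhCl(PPh3)3 (5 mol %), toluene–EtOH, 23 °C
Reagents that add atoms: none
Why: RhCl(PPh3)3 hydrogenates the cis-disubstituted C2=C3 alkene and leaves the trisubstituted, conjugated and flanked C7=C8 untouched, since homogeneous hydrogenation is strongly sensitive to alkene substitution; ring A now carries only the gem-dimethyl group and no stereocentre is created.

Step 9
Reactants: 11 6β-(tert-butyldimethylsilyloxy)-11-nor-5α-drim-7-en-9-one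
Product: 12 6β-(tert-butyldimethylsilyloxy)-5α-drima-7,9(11)-diene
Conditions: Ph3PCH3Br, KOtBu, toluene, 0 → 80 °C
Reagents that add atoms: methyltriphenylphosphonium bromide, C[P+](c1ccccc1)(c1ccccc1)c1ccccc1.[Br-]
Why: Wittig methylenation; the ketone has no α-hydrogen (C10 is quaternary, C8 is sp2), so the basic ylide can only add to the carbonyl, and methylenetriphenylphosphorane at elevated temperature is the usual answer to ketones flanked by a quaternary carbon. Addition is 1,2 and gives the s-trans diene.

Step 10
Reactants: 12 6β-(tert-butyldimethylsilyloxy)-5α-drima-7,9(11)-diene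
Product: 13 6β-(tert-butyldimethylsilyloxy)-5α-drim-7-ene-9α,11-diol
Conditions: OsO4 (5 mol %), N-methylmorpholine N-oxide, acetone–H2O, 0 → 23 °C
Reagents that add atoms: N-methylmorpholine N-oxide, C[N+]1([O-])CCOCC1; water, O
Why: OsO4 adds by [3+2] cycloaddition to the exocyclic methylene, the most open alkene terminus (C7=C8 is trisubstituted and deactivated by the allylic silyloxy group), from the α-face opposite the C10 methyl group, so that O9 is α and C11 stays β; C9 is set under substrate control. Catalytic dihydroxylation with an amine N-oxide as reoxidant is standard.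

Step 11
Reactants: 13 6β-(tert-butyldimethylsilyloxy)-5α-drim-7-ene-9α,11-diol
Product: 15 6β-(tert-butyldimethylsilyloxy)-9α-hydroxy-5α-drim-7-en-11-oic acid, via 9α-hydroxy 11-aldehyde 14 (not isolated)
Conditions: TEMPO (10 mol %), NaOCl (5 mol %), NaClO2, MeCN–phosphate buffer (pH 6.7), 35 °C
Reagents that add atoms: sodium chlorite, [Na+].[O-]Cl=O
Why: The oxoammonium salt generated from TEMPO oxidises the primary alcohol to the aldehyde 14, and chlorite takes 14 on to the acid in the same flask; the tertiary C9 hydroxyl cannot be oxidised and no glycol-cleaving oxidant is present.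

Step 12
Reactants: 15 6β-(tert-butyldimethylsilyloxy)-9α-hydroxy-5α-drim-7-en-11-oic acid
Product: 16 tert-butyl 6β-(tert-butyldimethylsilyloxy)-9α-hydroxy-5α-drim-7-en-11-oate
Conditions: tert-butyl 2,2,2-trichloroacetimidate, CH2Cl2–cyclohexane, 23 °C
Reagents that add atoms: tert-butyl 2,2,2-trichloroacetimidate, CC(C)(C)OC(=N)C(Cl)(Cl)Cl
Why: The carboxylic acid protonates the imidate and the carboxylate is alkylated on oxygen by the tert-butyl cation equivalent, a process indifferent to crowding at the acyl carbon; without added Lewis acid the tertiary alcohol is not etherified. The tert-butyl ester is a poor partner for lactonisation in step 13 and is later removed without base, nucleophile or metal.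

Step 13
Reactants: 16 tert-butyl 6β-(tert-butyldimethylsilyloxy)-9α-hydroxy-5α-drim-7-en-11-oate
Product: 17 tert-butyl 6β-(tert-butyldimethylsilyloxy)-9α-hydroxy-12-oxo-5α-drim-7-en-11-oate
Conditions: SeO2, 1,4-dioxane (trace H2O), 90 °C
Reagents that add atoms: selenium dioxide, O=[Se]=O
Why: Riley oxidation: an ene reaction of SeO2 at C7=C8 followed by a [2,3]-sigmatropic shift oxidises an allylic position on the fully substituted alkene carbon, and there C12 is the only one that carries hydrogen (C9 has none), so the site is dictated by the structure. With stoichiometric oxidant at 90 °C the selenium ester should collapse to the enal; no stereocentre is touched.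

Step 14
Reactants: 17 tert-butyl 6β-(tert-butyldimethylsilyloxy)-9α-hydroxy-12-oxo-5α-drim-7-en-11-oate
Product: 18 tert-butyl 6β,9α-dihydroxy-12-oxo-5α-drim-7-en-11-oate
Conditions: HF·pyridine, THF–pyridine, 0 → 23 °C
Reagents that add atoms: none
Why: Fluoride-assisted cleavage of the silyl ether under buffered acidic conditions, which the enal, the tertiary alcohol and the tert-butyl ester tolerate; basic fluoride sources that could deprotonate C6 are avoided.

Step 15
Reactants: 19 (2E,4E)-hexa-2,4-dienal
Product: 21 (2E,4E,6E)-octa-2,4,6-trienoic acid, via hexadienylidenemalonic acid 20 (not isolated)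
Conditions: malonic acid, pyridine, piperidine (cat.), 90 °C
Reagents that add atoms: malonic acid, OC(=O)CC(=O)O
Why: Doebner modification of the Knoevenagel condensation: the aldehyde condenses with malonic acid and the alkylidenemalonic acid 20 loses CO2 in hot pyridine to give the 2E acid; the 4E and 6E bonds are carried over from the dienal.

Step 16
Reactants: 18 tert-butyl 6β,9α-dihydroxy-12-oxo-5α-drim-7-en-11-oate; 21 (2E,4E,6E)-octa-2,4,6-trienoic acid
Product: 23 tert-butyl 9α-hydroxy-6β-[(2E,4E,6E)-octa-2,4,6-trienoyloxy]-12-oxo-5α-drim-7-en-11-oate, via mixed anhydride 22 (not isolated)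
Conditions: 21, 2,4,6-trichlorobenzoyl chloride, Et3N, THF, 0 °C; then 18, DMAP, toluene, 23 → 40 °C
Reagents that add atoms: none
Why: Yamaguchi esterification: the acid is activated as the mixed anhydride 22 and DMAP transfers the trienoyl group to the secondary 6β-hydroxyl; the tertiary C9 hydroxyl is too hindered to compete. The bond formed is acyl–oxygen, so C6 is not affected.

Step 17
Reactants: 23 tert-butyl 9α-hydroxy-6β-[(2E,4E,6E)-octa-2,4,6-trienoyloxy]-12-oxo-5α-drim-7-en-11-oate
Product: 24 ustusoic acid B, 9α-hydroxy-6β-[(2E,4E,6E)-octa-2,4,6-trienoyloxy]-12-oxo-5α-drim-7-en-11-oic acid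
Conditions: CF3CO2H–CH2Cl2 (1:4), 0 °C
Reagents that add atoms: none
Why: Acidolysis of the tert-butyl ester by alkyl–oxygen cleavage with loss of isobutene; the allylic ester at C6 and the tertiary alcohol at C9 should not ionise because the cations would sit beside or in conjugation with carbonyl groups. No base or nucleophile is present to attack the trienoate or the γ-acyloxy enal.

## Compound list

1 | mesityl oxide (4-methylpent-3-en-2-one) | CC(=O)C=C(C)C | starting material
2 | lithium 4-methylpenta-1,3-dien-2-olate | [Li]OC(=C)C=C(C)C | intermediate
3 | 4-methyl-2-(triisopropylsilyloxy)penta-1,3-diene | C=C(O[Si](C(C)C)(C(C)C)C(C)C)C=C(C)C | intermediate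
4 | 2,6-dimethyl-1,4-benzoquinone | CC1=CC(=O)C=C(C)C1=O | starting material
5 | 2-(triisopropylsilyloxy)-11-nor-5β-drima-2,7-diene-6,9-dione (cis-fused adduct; 10β-methyl) | O=C1C=C(C)C(=O)[C@@]2(C)CC(O[Si](C(C)C)(C(C)C)C(C)C)=CC(C)(C)[C@@H]12 | intermediate
6 | 2-(triisopropylsilyloxy)-11-nor-5α-drima-2,7-diene-6,9-dione (trans-fused) | O=C1C=C(C)C(=O)[C@@]2(C)CC(O[Si](C(C)C)(C(C)C)C(C)C)=CC(C)(C)[C@H]12 | intermediate
7 | 6β-hydroxy-2-(triisopropylsilyloxy)-11-nor-5α-drima-2,7-dien-9-one | O[C@@H]1C=C(C)C(=O)[C@@]2(C)CC(O[Si](C(C)C)(C(C)C)C(C)C)=CC(C)(C)[C@H]12 | intermediate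
8 | 6β-(tert-butyldimethylsilyloxy)-2-(triisopropylsilyloxy)-11-nor-5α-drima-2,7-dien-9-one | CC(C)(C)[Si](C)(C)O[C@@H]1C=C(C)C(=O)[C@@]2(C)CC(O[Si](C(C)C)(C(C)C)C(C)C)=CC(C)(C)[C@H]12 | intermediate
9 | 6β-(tert-butyldimethylsilyloxy)-9-oxo-11-nor-5α-drima-2,7-dien-2-yl trifluoromethanesulfonate | CC(C)(C)[Si](C)(C)O[C@@H]1C=C(C)C(=O)[C@@]2(C)CC(OS(=O)(=O)C(F)(F)F)=CC(C)(C)[C@H]12 | intermediate
10 | 6β-(tert-butyldimethylsilyloxy)-11-nor-5α-drima-2,7-dien-9-one | CC(C)(C)[Si](C)(C)O[C@@H]1C=C(C)C(=O)[C@@]2(C)CC=CC(C)(C)[C@H]12 | intermediate
11 | 6β-(tert-butyldimethylsilyloxy)-11-nor-5α-drim-7-en-9-one | CC(C)(C)[Si](C)(C)O[C@@H]1C=C(C)C(=O)[C@@]2(C)CCCC(C)(C)[C@H]12 | intermediate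
12 | 6β-(tert-butyldimethylsilyloxy)-5α-drima-7,9(11)-diene | CC(C)(C)[Si](C)(C)O[C@@H]1C=C(C)C(=C)[C@@]2(C)CCCC(C)(C)[C@H]12 | intermediate
13 | 6β-(tert-butyldimethylsilyloxy)-5α-drim-7-ene-9α,11-diol | CC(C)(C)[Si](C)(C)O[C@@H]1C=C(C)[C@](O)(CO)[C@@]2(C)CCCC(C)(C)[C@H]12 | intermediate
14 | 6β-(tert-butyldimethylsilyloxy)-9α-hydroxy-5α-drim-7-en-11-al | CC(C)(C)[Si](C)(C)O[C@@H]1C=C(C)[C@](O)(C=O)[C@@]2(C)CCCC(C)(C)[C@H]12 | intermediate
15 | 6β-(tert-butyldimethylsilyloxy)-9α-hydroxy-5α-drim-7-en-11-oic acid | CC(C)(C)[Si](C)(C)O[C@@H]1C=C(C)[C@](O)(C(=O)O)[C@@]2(C)CCCC(C)(C)[C@H]12 | intermediate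
16 | tert-butyl 6β-(tert-butyldimethylsilyloxy)-9α-hydroxy-5α-drim-7-en-11-oate | CC(C)(C)[Si](C)(C)O[C@@H]1C=C(C)[C@](O)(C(=O)OC(C)(C)C)[C@@]2(C)CCCC(C)(C)[C@H]12 | intermediate
17 | tert-butyl 6β-(tert-butyldimethylsilyloxy)-9α-hydroxy-12-oxo-5α-drim-7-en-11-oate | CC(C)(C)[Si](C)(C)O[C@@H]1C=C(C=O)[C@](O)(C(=O)OC(C)(C)C)[C@@]2(C)CCCC(C)(C)[C@H]12 | intermediate
18 | tert-butyl 6β,9α-dihydroxy-12-oxo-5α-drim-7-en-11-oate | O[C@@H]1C=C(C=O)[C@](O)(C(=O)OC(C)(C)C)[C@@]2(C)CCCC(C)(C)[C@H]12 | intermediate
19 | (2E,4E)-hexa-2,4-dienal | C/C=C/C=C/C=O | starting material
20 | 2-[(2E,4E)-hexa-2,4-dien-1-ylidene]malonic acid | C/C=C/C=C/C=C(C(=O)O)C(=O)O | intermediate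
21 | (2E,4E,6E)-octa-2,4,6-trienoic acid | C/C=C/C=C/C=C/C(=O)O | intermediate
22 | (2E,4E,6E)-octa-2,4,6-trienoic 2,4,6-trichlorobenzoic anhydride | C/C=C/C=C/C=C/C(=O)OC(=O)c1c(Cl)cc(Cl)cc1Cl | intermediate
23 | tert-butyl 9α-hydroxy-6β-[(2E,4E,6E)-octa-2,4,6-trienoyloxy]-12-oxo-5α-drim-7-en-11-oate | C/C=C/C=C/C=C/C(=O)O[C@@H]1C=C(C=O)[C@](O)(C(=O)OC(C)(C)C)[C@@]2(C)CCCC(C)(C)[C@H]12 | intermediate
24 | ustusoic acid B, 9α-hydroxy-6β-[(2E,4E,6E)-octa-2,4,6-trienoyloxy]-12-oxo-5α-drim-7-en-11-oic acid (5S,6R,9S,10S) | C/C=C/C=C/C=C/C(=O)O[C@@H]1C=C(C=O)[C@](O)(C(=O)O)[C@@]2(C)CCCC(C)(C)[C@H]12 | target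

## Step count and least certain steps

Total step count: 17. Longest linear sequence: 16 (steps 1 to 14, then 16 and 17); step 15 is a one-step branch.

Step 2 (key step).
- What may go wrong: slow cycloaddition, because the diene must reach its s-cis form against the Z-methyl group and must bond to a methyl-substituted quinone carbon. Under the strongly acidic catalyst this leaves time for protodesilylation of the diene, for a stepwise Mukaiyama–Michael addition that stops before ring closure, and for loss of facial selectivity through an uncatalysed background reaction.
- Fallback: from 3 and 4, the cycloaddition is run with an achiral Lewis acid that binds the same C6 carbonyl (BF3·OEt2 or SnCl4, CH2Cl2, −78 °C). This keeps the regiochemistry but gives 5 together with the enantiomer of the adduct F1. The two are separated by preparative chromatography on a chiral stationary phase, and the route is re-entered at 5.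

Step 3.
- What may go wrong: incomplete or unfavourable equilibration. Cis and trans isomers each carry one syn-axial interaction across ring A, so the equilibrium may not lie far to the trans side; air oxidation of the dienolate is a second hazard.
- Fallback (kinetic instead of thermodynamic control): from 5, deprotonation with KN(SiMe3)2 (THF, −78 °C) gives the potassium dienolate F2, which is protonated at −78 °C with acetic acid. Carbon protonation is expected on the α-face, away from the C10 and 4β methyl groups, and returns to 6. Because step 4 follows at −78 °C and then fixes C5 for good, a kinetic preference is enough.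

Step 4.
- What may go wrong: insufficient discrimination between the two carbonyls (attack at C9, or double reduction), since C6 is itself next to the neopentyl C5.
- Fallback: from 6, both carbonyls are reduced (excess NaBH4, CeCl3·7H2O, MeOH, 0 °C) to the 6β,9β-diol F3. MnO2 (CH2Cl2, 23 °C) should then re-oxidise the quasi-equatorial 9β-carbinol, whose axial C–H bond is aligned with the alkene, in preference to the quasi-axial, doubly shielded 6β-carbinol, returning to 7.

Step 10.
- What may go wrong: competing osmylation of C7=C8, which is trisubstituted and intrinsically the more electron-rich alkene, or double dihydroxylation.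
- Fallback: from 12, hydroboration with 9-borabicyclo[3.3.1]nonane (THF; then NaOH, H2O2) is selective for the terminal alkene, delivers hydrogen to C9 from the α-face and gives the 11-alcohol F4. Oxidation with SO3·pyridine, DMSO and iPr2NEt gives the β,γ-unsaturated 11-aldehyde F5. Its potassium dienolate (KN(SiMe3)2, −78 °C) is hydroxylated at C9 on the α-face with 2-(phenylsulfonyl)-3-phenyloxaziridine to give 14, isolated in this variant and taken to 15 by the chlorite half of step 11.

Step 13.
- What may go wrong: a slow ene step on an alkene flanked by three electron-withdrawing groups, and closure of any C12 alcohol that escapes further oxidation onto C11 to give the 11,12-lactone, a dead end. The tert-butyl ester is there to slow this, but cannot exclude it.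
- Fallback: from 16, Wohl–Ziegler bromination (N-bromosuccinimide, cat. dibenzoyl peroxide, PhCF3, 80 °C) gives the allylic 12-bromide F6, and Kornblum oxidation (DMSO, NaHCO3, 60 °C) reaches the aldehyde level without a free alcohol, returning to 17.

Step 16.
- What may go wrong: slow acylation of the axial 6β-hydroxyl, which is syn to two methyl groups, giving the activated trienoic acid time to deconjugate through a vinylketene.
- Fallback: from 18, the alcohol is acylated with the small and very reactive (diethoxyphosphoryl)acetic acid and N,N′-dicyclohexylcarbodiimide (CH2Cl2) to the 6β-phosphonoacetate F7. A Horner–Wadsworth–Emmons olefination with an excess of 19 (LiCl, DBU, MeCN) then builds the 2E double bond on the ester and returns to 23. The excess of the unhindered 19 is meant to outrun the hindered C12 aldehyde of the substrate itself.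

## Further compounds

F1 | step 2 | enantiomer of 5, 2-(triisopropylsilyloxy)-11-nor-drima-2,7-diene-6,9-dione (5α-H; 10α-methyl; cis-fused) | O=C1C=C(C)C(=O)[C@]2(C)CC(O[Si](C(C)C)(C(C)C)C(C)C)=CC(C)(C)[C@H]12
F2 | step 3 | potassium 9-oxo-2-(triisopropylsilyloxy)-11-nordrima-2,5,7-trien-6-olate (10β-methyl) | [K+].[O-]C1=C2C(C)(C)C=C(O[Si](C(C)C)(C(C)C)C(C)C)C[C@]2(C)C(=O)C(C)=C1
F3 | step 4 | 2-(triisopropylsilyloxy)-11-nor-5α-drima-2,7-diene-6β,9β-diol | O[C@@H]1C=C(C)[C@H](O)[C@@]2(C)CC(O[Si](C(C)C)(C(C)C)C(C)C)=CC(C)(C)[C@H]12
F4 | step 10 | 6β-(tert-butyldimethylsilyloxy)-5α,9α(H)-drim-7-en-11-ol | CC(C)(C)[Si](C)(C)O[C@@H]1C=C(C)[C@H](CO)[C@@]2(C)CCCC(C)(C)[C@H]12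
F5 | step 10 | 6β-(tert-butyldimethylsilyloxy)-5α,9α(H)-drim-7-en-11-al | CC(C)(C)[Si](C)(C)O[C@@H]1C=C(C)[C@H](C=O)[C@@]2(C)CCCC(C)(C)[C@H]12
F6 | step 13 | tert-butyl 12-bromo-6β-(tert-butyldimethylsilyloxy)-9α-hydroxy-5α-drim-7-en-11-oate | CC(C)(C)[Si](C)(C)O[C@@H]1C=C(CBr)[C@](O)(C(=O)OC(C)(C)C)[C@@]2(C)CCCC(C)(C)[C@H]12
F7 | step 16 | tert-butyl 6β-[2-(diethoxyphosphoryl)acetoxy]-9α-hydroxy-12-oxo-5α-drim-7-en-11-oate | CCOP(=O)(OCC)CC(=O)O[C@@H]1C=C(C=O)[C@](O)(C(=O)OC(C)(C)C)[C@@]2(C)CCCC(C)(C)[C@H]12
A1 | alternative 1 | 3-hydroxy-4-methyl-2H-pyran-2-one | O=C1OC=CC(C)=C1O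
A2 | alternative 1 | 2,4,4-trimethylcyclohex-2-en-1-one | CC1=CC(C)(C)CCC1=O
A3 | alternative 1 | 9α-hydroxy-1-oxo-5β-drim-7-en-11,6β-olide (cis-fused bridged lactone) | O3[C@@H]1C=C(C)[C@](O)(C3=O)[C@@]2(C)C(=O)CCC(C)(C)[C@@H]12
A4 | alternative 2 | methyl 5α-drima-6,8-dien-11-oate | C1=CC(C)=C(C(=O)OC)[C@@]2(C)CCCC(C)(C)[C@H]12
A5 | alternative 2 | methyl 6α,9α-epidioxy-5α-drim-7-en-11-oate | O3[C@H]1C=C(C)[C@](O3)(C(=O)OC)[C@@]2(C)CCCC(C)(C)[C@H]12
A6 | alternative 2 | methyl 9α-hydroxy-6-oxo-5α-drim-7-en-11-oate | O=C1C=C(C)[C@](O)(C(=O)OC)[C@@]2(C)CCCC(C)(C)[C@H]12
A7 | alternative 3 | 2,2,2-trifluoroethyl (2E,8Z,10E)-3,7,7-trimethyl-9-(triisopropylsilyloxy)dodeca-2,8,10-trienoate | FC(F)(F)COC(=O)/C=C(\C)CCCC(C)(C)/C=C(O[Si](C(C)C)(C(C)C)C(C)C)/C=C/C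
A8 | alternative 3 | 2,2,2-trifluoroethyl 8β-methyl-6-(triisopropylsilyloxy)-5α,9α(H)-drim-6-en-11-oate (trans-fused) | CC(C)[Si](C(C)C)(C(C)C)OC1=C[C@H](C)[C@H](C(=O)OCC(F)(F)F)[C@@]2(C)CCCC(C)(C)[C@H]12
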